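Ring A (the benzoate ring) is cut at two neighbouring carbons: carbon 6, bearing the diaryl ether oxygen, and carbon 5, bearing CH2OH, with the carbon 4 oxygen beside carbon 5. This is the pattern in which a 3-alkoxyaryne accepts a nucleophile and then an electrophile. In one flask, the phenoxide of ring B (the phthalide arene) adds through its carbon 5 oxygen to a ring A 5,6-aryne and carbon dioxide caps the resulting carbon 5 anion. The aryne precursor is a ring A 2-silylaryl triflate (SiMe3 on carbon 5, triflate on carbon 6, MOM ether on carbon 4) from orcinol; the phenol is an acetonide-protected hydroxyphthalide from methyl gallate.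

Key step: step 12

Numbering used below: ring A carbons 1 to 6 carry CO2Me, CH3, H, OH, CH2OH and O-aryl in that order. Ring B is numbered as a phthalide: lactone CH2 on carbon 3a, CH3 on carbon 4, the ether oxygen on carbon 5, hydroxyls on carbons 6 and 7, and the lactone carbonyl on carbon 7a. No compound in the route has a stereocentre.

Remark on ring A: electrophilic halogenation of 2,4-dioxygenated 6-methylbenzoates is divided between the carbon flanked by the two oxygens and the carbon between oxygen and methyl, and bases deprotonate the benzylic methyl of such esters. Silicon is therefore placed on the future ring A carbon 5 by directed lithiation of orcinol bis(MOM) ether before the ester exists.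

Remark on ring B: its three oxygens are contiguous and so are its three carbon substituents, which is the gallic acid pattern. Methyl gallate is the starting material, and its only possible ketal leaves the future ring B carbon 5 hydroxyl free.

Remark on the coupling: the phenoxide is made with KH and the reaction is run in THF, so that no conjugate acid and no acidic solvent competes with CO2 for the aryl anion.

Assumption: orcinol (anhydrous), methyl gallate and carbon dioxide are bought.

**Ring A: aryne precursor**

Step 1
Reactants: 1 orcinol (5-methylbenzene-1,3-diol)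
Product: 2 1,3-bis(methoxymethoxy)-5-methylbenzene
Conditions: NaH, MOMCl, DMF, 0 °C → rt
Reagents that add atoms: chloromethyl methyl ether (MOMCl), COCCl
Why: Williamson-type O-alkylation of both phenoxides gives the bis-acetal, whose oxygens direct the two lithiations that follow.

Step 2
Reactants: 2 1,3-bis(methoxymethoxy)-5-methylbenzene
Product: 4 [2,6-bis(methoxymethoxy)-4-methylphenyl]trimethylsilane, via flanked aryllithium 3 (not isolated)
Conditions: n-BuLi, THF, 0 °C → rt; TMSCl, −78 °C → rt
Reagents that add atoms: chlorotrimethylsilane, C[Si](C)(C)Cl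
Why: Directed ortho-metalation takes the most acidic ring position, the carbon flanked by both MOM ethers, and silylation of aryllithium 3 puts silicon on the future ring A carbon 5 with no competing site.

Step 3
Reactants: 4 [2,6-bis(methoxymethoxy)-4-methylphenyl]trimethylsilane
Product: 6 methyl 2,4-bis(methoxymethoxy)-6-methyl-3-(trimethylsilyl)benzoate, via ring aryllithium 5 (not isolated)
Conditions: s-BuLi, TMEDA, THF, −78 → −40 °C; ClCO2Me (inverse addition), −78 °C → rt
Reagents that add atoms: methyl chloroformate, COC(=O)Cl
Why: With the doubly activated position blocked by silicon, a second directed ortho-metalation takes the only remaining position next to a MOM ether (the two are equivalent by symmetry), and acylation of aryllithium 5 gives a benzoate too hindered to add a second aryllithium.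

Step 4
Reactants: 6 methyl 2,4-bis(methoxymethoxy)-6-methyl-3-(trimethylsilyl)benzoate
Product: 7 methyl 2-hydroxy-4-(methoxymethoxy)-6-methyl-3-(trimethylsilyl)benzoate
Conditions: MgBr2·OEt2, Et2O/CH2Cl2, 0 °C → rt; aq. NH4Cl
Reagents that add atoms: none
Why: Magnesium chelated between the ester carbonyl and the neighbouring acetal oxygen should activate only the MOM ether on ring A carbon 6 for bromide-assisted cleavage (chelation-controlled Lewis-acid ether cleavage), while the aprotic medium spares the acid-sensitive aryl–silicon bond.

Step 5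
Reactants: 7 methyl 2-hydroxy-4-(methoxymethoxy)-6-methyl-3-(trimethylsilyl)benzoate
Product: 8 methyl 4-(methoxymethoxy)-6-methyl-2-(trifluoromethanesulfonyloxy)-3-(trimethylsilyl)benzoate
Conditions: Tf2O, pyridine, CH2Cl2, 0 °C
Reagents that add atoms: triflic anhydride, O=S(=O)(OS(=O)(=O)C(F)(F)F)C(F)(F)F
Why: O-sulfonylation of the chelated phenol gives the 2-silylaryl triflate (SiMe3 on carbon 5, triflate on carbon 6 and MOM ether on carbon 4 of ring A), the standard fluoride-triggered aryne precursor.

**Ring B: phenol**

Step 6
Reactants: 9 methyl gallate (methyl 3,4,5-trihydroxybenzoate)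
Product: 10 methyl 7-hydroxy-2,2-dimethyl-1,3-benzodioxole-5-carboxylate
Conditions: 2,2-dimethoxypropane, TsOH·H2O (cat.), toluene, reflux
Reagents that add atoms: 2,2-dimethoxypropane, COC(C)(C)OC
Why: Acid-catalysed transketalisation ties two adjacent hydroxyls of the symmetric triol into an isopropylidene ketal, which leaves exactly one phenol free, the future ether oxygen on ring B carbon 5.

Step 7
Reactants: 10 methyl 7-hydroxy-2,2-dimethyl-1,3-benzodioxole-5-carboxylate
Product: 11 methyl 6-bromo-7-hydroxy-2,2-dimethyl-1,3-benzodioxole-5-carboxylate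
Conditions: NBS, i-Pr2NH (cat.), CH2Cl2, 0 °C
Reagents that add atoms: N-bromosuccinimide, O=C1CCC(=O)N1Br
Why: Amine-mediated ortho-selective bromination of phenols, in which the N-bromoamine is held by a hydrogen bond to the hydroxyl, should place bromine on position 6 of the benzodioxole, the only free position ortho to the hydroxyl and the future ring B carbon 4.

Step 8
Reactants: 11 methyl 6-bromo-7-hydroxy-2,2-dimethyl-1,3-benzodioxole-5-carboxylate
Product: 12 methyl 7-hydroxy-2,2,6-trimethyl-1,3-benzodioxole-5-carboxylate
Conditions: trimethylboroxine, Pd(OAc)2, SPhos, K3PO4, dioxane/H2O (10:1), 100 °C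
Reagents that add atoms: trimethylboroxine, CB1OB(C)OB(C)O1
Why: Suzuki–Miyaura coupling replaces bromine by methyl, the bulky electron-rich phosphine allowing oxidative addition and transmetalation at the doubly flanked carbon.

Step 9
Reactants: 12 methyl 7-hydroxy-2,2,6-trimethyl-1,3-benzodioxole-5-carboxylate
Product: 13 6-(hydroxymethyl)-2,2,5-trimethyl-1,3-benzodioxol-4-ol
Conditions: LiAlH4, THF, 0 °C → rt; H2O, aq. NaOH
Reagents that add atoms: none
Why: Hydride reduction of the ester gives the benzylic alcohol that becomes the lactone CH2, and the aryl ketal is inert to LiAlH4.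

Step 10
Reactants: 13 6-(hydroxymethyl)-2,2,5-trimethyl-1,3-benzodioxol-4-ol
Product: 14 6-(hydroxymethyl)-7-iodo-2,2,5-trimethyl-1,3-benzodioxol-4-ol
Conditions: NIS, MeCN, 0 °C
Reagents that add atoms: N-iodosuccinimide, O=C1CCC(=O)N1I
Why: Electrophilic aromatic iodination can only take the single remaining ring position, which is para to the free hydroxyl and ortho to a ketal oxygen.

Step 11
Reactants: 14 6-(hydroxymethyl)-7-iodo-2,2,5-trimethyl-1,3-benzodioxol-4-ol
Product: 15 5-hydroxy-6,7-(isopropylidenedioxy)-4-methylisobenzofuran-1(3H)-one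
Conditions: Pd(OAc)2, dppf, CO (1 atm), Et3N, DMF, 80 °C
Reagents that add atoms: carbon monoxide, [C-]#[O+]
Why: Palladium-catalysed carbonylative lactonisation (oxidative addition into the carbon–iodine bond, CO insertion, capture of the acylpalladium by the neighbouring CH2OH) closes the phthalide with its carbonyl on the carbon next to the ketal oxygen, so the position of iodine fixes the lactone orientation.

**Coupling and completion**

Step 12
Reactants: 8 methyl 4-(methoxymethoxy)-6-methyl-2-(trifluoromethanesulfonyloxy)-3-(trimethylsilyl)benzoate; 15 5-hydroxy-6,7-(isopropylidenedioxy)-4-methylisobenzofuran-1(3H)-one; 16 carbon dioxide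
Product: 20 2-[(6,7-isopropylidenedioxy-4-methyl-1-oxo-1,3-dihydroisobenzofuran-5-yl)oxy]-3-(methoxycarbonyl)-6-(methoxymethoxy)-4-methylbenzoic acid, via potassium phenoxide 17 (not isolated), via ring A aryne 18 (not isolated), via arylpotassium 19 (not isolated)
Conditions: 15, KH, THF, 0 °C; then 18-crown-6, KF, CO2 (1 atm), 8 added over several hours, 0 °C → rt; cold 1 M HCl work-up (brief)
Reagents that add atoms: none
Why: Proposed new method: KF/18-crown-6 attacks silicon of 8 and expels triflate to give aryne 18, phenoxide 17 adds to ring A carbon 6, and the carbon 5 aryl anion 19, kept free of proton donors in THF, is trapped by dissolved CO2, so the aryl ether carbon–oxygen bond and the carbon–carbon bond at carbon 5 are made in one flask. The closest known reaction types are the three-component couplings of arynes with amines or isocyanides and CO2 and the two-component O-arylation of phenols by 2-silylaryl triflates, whereas a phenoxide/aryne/CO2 coupling is not established. No ring is closed and no stereocentre is formed. The selectivity needed is addition at carbon 6 and not at carbon 5: the σ-withdrawing oxygen on carbon 4 distorts the aryne so that nucleophiles enter at the carbon meta to it and the developing charge rests on carbon 5 beside that oxygen, whereas the bulk and the weaker inductive pull of the ester on carbon 1 act in the opposite sense. Ring B has no free aromatic hydrogen, so Kolbe–Schmitt carboxylation of the phenoxide cannot compete, and slow addition of 8 keeps the aryne concentration low against fluoride and the product carboxylate.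

Step 13
Reactants: 20 2-[(6,7-isopropylidenedioxy-4-methyl-1-oxo-1,3-dihydroisobenzofuran-5-yl)oxy]-3-(methoxycarbonyl)-6-(methoxymethoxy)-4-methylbenzoic acid
Product: 21 methyl 3-(hydroxymethyl)-2-[(6,7-isopropylidenedioxy-4-methyl-1-oxo-1,3-dihydroisobenzofuran-5-yl)oxy]-4-(methoxymethoxy)-6-methylbenzoate
Conditions: BH3·SMe2, THF, 0 °C → rt; MeOH
Reagents that add atoms: none
Why: Borane reduces carboxylic acids through acyloxyboranes far faster than esters or lactones (chemoselective electrophilic hydride reduction), so only the carboxyl on ring A carbon 5 should be taken to the hydroxymethyl group while the hindered methyl ester, the phthalide, the MOM ether and the ketal stay intact.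

Step 14
Reactants: 21 methyl 3-(hydroxymethyl)-2-[(6,7-isopropylidenedioxy-4-methyl-1-oxo-1,3-dihydroisobenzofuran-5-yl)oxy]-4-(methoxymethoxy)-6-methylbenzoate
Product: 22 methyl 2-[(6,7-dihydroxy-4-methyl-1-oxo-1,3-dihydroisobenzofuran-5-yl)oxy]-4-hydroxy-3-(hydroxymethyl)-6-methylbenzoate (Compound NP-007516)
Conditions: 2 M aq. H2SO4/THF (1:3), 45–50 °C, high dilution
Reagents that add atoms: none
Why: Acid-catalysed hydrolysis cleaves the MOM acetal and the isopropylidene ketal in one operation, and a non-nucleophilic acid in dilute aqueous THF means that water returns the ortho-hydroxybenzylic alcohol if it ionises.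

**Compound list**

1 | orcinol (5-methylbenzene-1,3-diol) | Cc1cc(O)cc(O)c1 | starting material
2 | 1,3-bis(methoxymethoxy)-5-methylbenzene | Cc1cc(OCOC)cc(OCOC)c1 | intermediate
3 | [2,6-bis(methoxymethoxy)-4-methylphenyl]lithium (not isolated) | [Li]c1c(OCOC)cc(C)cc1OCOC | intermediate
4 | [2,6-bis(methoxymethoxy)-4-methylphenyl]trimethylsilane | Cc1cc(OCOC)c([Si](C)(C)C)c(OCOC)c1 | intermediate
5 | [2,4-bis(methoxymethoxy)-6-methyl-3-(trimethylsilyl)phenyl]lithium (not isolated) | [Li]c1c(C)cc(OCOC)c([Si](C)(C)C)c1OCOC | intermediate
6 | methyl 2,4-bis(methoxymethoxy)-6-methyl-3-(trimethylsilyl)benzoate | COC(=O)c1c(C)cc(OCOC)c([Si](C)(C)C)c1OCOC | intermediate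
7 | methyl 2-hydroxy-4-(methoxymethoxy)-6-methyl-3-(trimethylsilyl)benzoate | COC(=O)c1c(C)cc(OCOC)c([Si](C)(C)C)c1O | intermediate
8 | methyl 4-(methoxymethoxy)-6-methyl-2-(trifluoromethanesulfonyloxy)-3-(trimethylsilyl)benzoate | COC(=O)c1c(C)cc(OCOC)c([Si](C)(C)C)c1OS(=O)(=O)C(F)(F)F | intermediate
9 | methyl gallate (methyl 3,4,5-trihydroxybenzoate) | COC(=O)c1cc(O)c(O)c(O)c1 | starting material
10 | methyl 7-hydroxy-2,2-dimethyl-1,3-benzodioxole-5-carboxylate | COC(=O)c1cc(O)c2OC(C)(C)Oc2c1 | intermediate
11 | methyl 6-bromo-7-hydroxy-2,2-dimethyl-1,3-benzodioxole-5-carboxylate | COC(=O)c1c(Br)c(O)c2OC(C)(C)Oc2c1 | intermediate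
12 | methyl 7-hydroxy-2,2,6-trimethyl-1,3-benzodioxole-5-carboxylate | COC(=O)c1c(C)c(O)c2OC(C)(C)Oc2c1 | intermediate
13 | 6-(hydroxymethyl)-2,2,5-trimethyl-1,3-benzodioxol-4-ol | OCc1c(C)c(O)c2OC(C)(C)Oc2c1 | intermediate
14 | 6-(hydroxymethyl)-7-iodo-2,2,5-trimethyl-1,3-benzodioxol-4-ol | OCc1c(C)c(O)c2OC(C)(C)Oc2c1I | intermediate
15 | 5-hydroxy-6,7-(isopropylidenedioxy)-4-methylisobenzofuran-1(3H)-one | Cc1c(O)c2OC(C)(C)Oc2c2C(=O)OCc12 | intermediate
16 | carbon dioxide | O=C=O | starting material
17 | potassium 6,7-(isopropylidenedioxy)-4-methyl-1-oxo-1,3-dihydroisobenzofuran-5-olate (not isolated) | Cc1c([O-])c2OC(C)(C)Oc2c2C(=O)OCc12.[K+] | intermediate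
18 | methyl 4-(methoxymethoxy)-6-methyl-2,3-didehydrobenzoate, the 5,6-aryne of ring A (not isolated) | COC(=O)C1=C(C)C=C(OCOC)C#C1 | intermediate
19 | potassium salt of the ring A carbon 5 aryl anion of the diaryl ether (not isolated) | COC(=O)c1c(C)cc(OCOC)[c-]c1Oc1c(C)c2COC(=O)c2c2OC(C)(C)Oc12.[K+] | intermediate
20 | 2-[(6,7-isopropylidenedioxy-4-methyl-1-oxo-1,3-dihydroisobenzofuran-5-yl)oxy]-3-(methoxycarbonyl)-6-(methoxymethoxy)-4-methylbenzoic acid | COC(=O)c1c(C)cc(OCOC)c(C(=O)O)c1Oc1c(C)c2COC(=O)c2c2OC(C)(C)Oc12 | intermediate
21 | methyl 3-(hydroxymethyl)-2-[(6,7-isopropylidenedioxy-4-methyl-1-oxo-1,3-dihydroisobenzofuran-5-yl)oxy]-4-(methoxymethoxy)-6-methylbenzoate | COC(=O)c1c(C)cc(OCOC)c(CO)c1Oc1c(C)c2COC(=O)c2c2OC(C)(C)Oc12 | intermediate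
22 | methyl 2-[(6,7-dihydroxy-4-methyl-1-oxo-1,3-dihydroisobenzofuran-5-yl)oxy]-4-hydroxy-3-(hydroxymethyl)-6-methylbenzoate (Compound NP-007516) | COC(=O)c1c(C)cc(O)c(CO)c1Oc1c(C)c2c(c(O)c1O)C(=O)OC2 | target

**Step count**

Total: 14 steps. Longest linear sequence: 9 steps (steps 6 to 11, then 12, 13 and 14, from methyl gallate). The ring A branch has 5 steps before the coupling.

**Steps most likely to fail**

Step 12 (it bears the label Proposed new method). Three processes can defeat it. The aryl anion may be protonated before it meets CO2, which would give the plain diaryl ether. The phenoxide may add at ring A carbon 5 under the steric pressure of the ester on carbon 1. The aryne may be consumed by fluoride or by the product carboxylate. The fallback uses known reaction types, fixes the ether position by a leaving group and takes the one-carbon unit on ring A carbon 5 from CO. It sets out from 8. Ipso-iododesilylation with ICl (CH2Cl2, −78 → 0 °C) should give methyl 3-iodo-4-(methoxymethoxy)-6-methyl-2-(trifluoromethanesulfonyloxy)benzoate F1. Palladium-catalysed reductive carbonylation (PdCl2(PPh3)2, CO, Et3SiH, Na2CO3, DMF, 80 °C), in which zerovalent palladium inserts into the carbon–iodine bond in preference to the aryl triflate, should give methyl 3-formyl-4-(methoxymethoxy)-6-methyl-2-(trifluoromethanesulfonyloxy)benzoate F2. SNAr displacement of the triflate, which is activated by the ortho formyl and ortho ester groups, by the caesium salt of 15 (Cs2CO3, DMF, rt → 50 °C) should give methyl 3-formyl-2-[(6,7-isopropylidenedioxy-4-methyl-1-oxo-1,3-dihydroisobenzofuran-5-yl)oxy]-4-(methoxymethoxy)-6-methylbenzoate F3. NaBH4 (THF/MeOH, 0 °C) then reduces only the aldehyde, and the route is rejoined at 21.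

Step 4. The two MOM ethers may be discriminated poorly, so that both are lost, or adventitious HBr may cleave the aryl–silicon bond. The fallback makes full cleavage the aim and lets the hydrogen bond do the sorting. It sets out from 6. Both acetals are removed under Lewis-acid/thiol conditions (ZnBr2, n-PrSH, CH2Cl2, rt) to give methyl 2,4-dihydroxy-6-methyl-3-(trimethylsilyl)benzoate F4. Only the non-chelated hydroxyl on ring A carbon 4 is then re-protected (MOMCl, i-Pr2NEt, CH2Cl2, 0 °C), since the hydroxyl on carbon 6 is locked to the ester carbonyl and shielded by silicon. This returns to 7.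

Step 7. Bromination may go para to the hydroxyl (position 4 of the benzodioxole) or twice, which would put the methyl group of ring B in the wrong place. The fallback delivers the carbon through the phenol oxygen and can therefore only reach the ortho position. It sets out from 10. Gassman ortho-alkylation (Me2S, NCS, CH2Cl2, −25 °C; then Et3N), a [2,3]-sigmatropic shift of the aryloxysulfonium ylide, should give methyl 7-hydroxy-2,2-dimethyl-6-[(methylsulfanyl)methyl]-1,3-benzodioxole-5-carboxylate F5. Desulfurisation with Raney Ni in ethanol then gives 12, so steps 7 and 8 are both bypassed.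

Further compounds
F1 | step 12 | methyl 3-iodo-4-(methoxymethoxy)-6-methyl-2-(trifluoromethanesulfonyloxy)benzoate | COC(=O)c1c(C)cc(OCOC)c(I)c1OS(=O)(=O)C(F)(F)F
F2 | step 12 | methyl 3-formyl-4-(methoxymethoxy)-6-methyl-2-(trifluoromethanesulfonyloxy)benzoate | COC(=O)c1c(C)cc(OCOC)c(C=O)c1OS(=O)(=O)C(F)(F)F
F3 | step 12 | methyl 3-formyl-2-[(6,7-isopropylidenedioxy-4-methyl-1-oxo-1,3-dihydroisobenzofuran-5-yl)oxy]-4-(methoxymethoxy)-6-methylbenzoate | COC(=O)c1c(C)cc(OCOC)c(C=O)c1Oc1c(C)c2COC(=O)c2c2OC(C)(C)Oc12
F4 | step 4 | methyl 2,4-dihydroxy-6-methyl-3-(trimethylsilyl)benzoate | COC(=O)c1c(C)cc(O)c([Si](C)(C)C)c1O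
F5 | step 7 | methyl 7-hydroxy-2,2-dimethyl-6-[(methylsulfanyl)methyl]-1,3-benzodioxole-5-carboxylate | COC(=O)c1c(CSC)c(O)c2OC(C)(C)Oc2c1
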